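**Plan**

1. Retrosynthetic cuts: (a) the C6–O acyl bond and the silyl ether; (b) the 3(2H)-furanone ring at two of its bonds, C1–C2 and O–C3; (c) C6–C7 (allylation); (d) the lactone bonds C8–O/C7–C8.
2. Enabling feature: the furanone ring (O, C10, C1, C2, C3) is the α-hydroxy-acyl unit O–C10–C1(=O) of a tertiary α-hydroxy acid added across an alkyne C2≡C3. C10 with its methyl, CH2 and carboxyl carbon maps onto (R)-citramalic acid, and C2–C6 with the Z-C4=C5 alkene onto commercial (Z)-3-methylpent-2-en-4-yn-1-ol.
3. The trans-fused lactone and the Z-alkene hold the acyl end (C1) and the alkyne end (C2) on the same side, so one acyl–alkyne coupling can close the ten-membered carbocycle and hand the tertiary hydroxyl an ynone for the furanone closure.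
4. Forward order: α-methylene-γ-butyrolactone (step 3; temporarily a butenolide in 8) → union of the halves at C6–C7 (step 6) → side-chain ester (step 10) → ten-membered carbocycle and, last, the furanone in one operation (step 15). Helpers: acetonide (masks C1–OH/C10–OH), S-ethyl thioester (activating group, leaves in the key step), TBS (removed last).
5. Stereochemistry: C10 from (R)-citramalic acid; C8 by catalyst-controlled iridium allylation; C7 and C6 from the chair transition state of the ring-locked allylchromium reagent, anti to the C8 substituent; C3′ from methyl (R)-3-hydroxybutanoate; C4=C5 geometry from the Z-enynol; C2=C3 geometry from the five-membered ring.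

Key step: step 15

Remark: germacrane numbering is used (C1 furanone carbonyl, C2=C3 enol ether, C4=C5, C6 acyloxy carbon, C7, C8 lactone carbinol, C9, C10 quaternary carbon, C11–C13 methylene lactone); carbonate 4 is assumed purchasable (otherwise one step from methyl 2-(hydroxymethyl)acrylate and Boc2O).

**Route**

Step 1
Reactants: 1 (R)-citramalic acid
Product: 2 (2R)-2-methylbutane-1,2,4-triol
Conditions: BH3·SMe2, B(OMe)3, THF, 0 °C → rt; MeOH quench
Reagents that add atoms: none
Why: Borane reduces both carboxyl groups of the hydroxy diacid to primary alcohols (carboxylic acid reduction) without touching the tertiary carbinol, so C10 (R) is carried over unchanged from the chiral pool.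

Step 2
Reactants: 2 (2R)-2-methylbutane-1,2,4-triol
Product: 3 2-[(4R)-2,2,4-trimethyl-1,3-dioxolan-4-yl]ethan-1-ol
Conditions: 2,2-dimethoxypropane, TsOH·H2O (cat.), acetone, rt
Reagents that add atoms: 2,2-dimethoxypropane, COC(C)(C)OC
Why: Acid-catalysed acetalization should select the five-membered dioxolane of the vicinal primary/tertiary diol over the six-membered alternative (thermodynamic control), masking C1–OH and C10–OH and leaving the C8 hydroxyl free.

Step 3
Reactants: 3 2-[(4R)-2,2,4-trimethyl-1,3-dioxolan-4-yl]ethan-1-ol; 4 methyl 2-{[(tert-butoxycarbonyl)oxy]methyl}prop-2-enoate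
Product: 6 (5R)-3-methylidene-5-{[(4R)-2,2,4-trimethyl-1,3-dioxolan-4-yl]methyl}oxolan-2-one, via hydroxy ester 5 (not isolated)
Conditions: [Ir(cod)Cl]2 (2.5 mol %), (R)-SEGPHOS (5 mol %), 4-chloro-3-nitrobenzoic acid (10 mol %), Cs2CO3 (20 mol %), THF, 60 °C
Reagents that add atoms: none
Why: Krische allylation in its 2-(alkoxycarbonyl)allylation form: the iridium catalyst dehydrogenates the primary alcohol, the chiral bisphosphine directs the 2-(methoxycarbonyl)allyl group to the Re face of the transient aldehyde (catalyst control of C8; should the (R)-ligand give the opposite sense, its antipode is used), and hydroxy ester 5 lactonizes under the basic conditions.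

Step 4
Reactants: 6 (5R)-3-methylidene-5-{[(4R)-2,2,4-trimethyl-1,3-dioxolan-4-yl]methyl}oxolan-2-one
Product: 8 (5S)-3-(bromomethyl)-5-{[(4R)-2,2,4-trimethyl-1,3-dioxolan-4-yl]methyl}furan-2(5H)-one, via dibromide 7 (not isolated)
Conditions: Br2, CH2Cl2, 0 °C; then Et3N, 0 °C → rt
Reagents that add atoms: bromine, BrBr
Why: Bromine addition to the exocyclic alkene and amine-induced dehydrobromination of the tertiary bromide toward the ring CH2 (the addition–elimination that turns dibromoisobutyrates into 2-(bromomethyl)acrylates) should give the conjugated butenolide with an allylic bromide, the cold and brief amine treatment keeping the γ-stereocenter C8 intact (its descriptor changes only through CIP priorities).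

Step 5
Reactants: 9 (2Z)-3-methylpent-2-en-4-yn-1-ol
Product: 10 (2Z)-3-methylpent-2-en-4-ynal
Conditions: TEMPO (10 mol %), PhI(OAc)2, CH2Cl2, rt
Reagents that add atoms: none
Why: Oxoammonium (TEMPO/PhI(OAc)2) oxidation of the allylic alcohol stops at the aldehyde and uses no acid or base strong enough to isomerize the Z-alkene.

Step 6
Reactants: 8 (5S)-3-(bromomethyl)-5-{[(4R)-2,2,4-trimethyl-1,3-dioxolan-4-yl]methyl}furan-2(5H)-one; 10 (2Z)-3-methylpent-2-en-4-ynal
Product: 11 (4S,5S)-4-[(1R,2Z)-1-hydroxy-3-methylpent-2-en-4-yn-1-yl]-3-methylidene-5-{[(4R)-2,2,4-trimethyl-1,3-dioxolan-4-yl]methyl}oxolan-2-one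
Conditions: CrCl2 (3 equiv), THF, rt; aqueous work-up
Reagents that add atoms: none
Why: Nozaki–Hiyama-type (Barbier-type) chromium-mediated allylation: the ring-locked, E-type allylchromium reagent should add through its γ-carbon C7 in a chair-like Zimmerman–Traxler transition state, on the ring face anti to the C8 side chain (7,8-trans) and with the aldehyde substituent equatorial (6,7-anti, that is 6R), regenerating the exocyclic methylene.

Step 7
Reactants: 12 methyl (3R)-3-hydroxybutanoate
Product: 13 methyl (3R)-3-[(tert-butyldimethylsilyl)oxy]butanoate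
Conditions: TBSCl, imidazole, DMF, rt
Reagents that add atoms: tert-butyldimethylsilyl chloride, CC(C)(C)[Si](C)(C)Cl
Why: Standard silylation of the secondary alcohol protects the hydroxyl for the enolate chemistry and the esterification without touching the stereocenter.

Step 8
Reactants: 13 methyl (3R)-3-[(tert-butyldimethylsilyl)oxy]butanoate
Product: 16 methyl (3R)-3-[(tert-butyldimethylsilyl)oxy]-2-methylidenebutanoate, via Mannich base 14 (not isolated), via ammonium iodide 15 (not isolated)
Conditions: LDA, THF, −78 °C; CH2=NMe2+ I−, −78 → 0 °C; then MeI, MeOH, rt; then DBU, CH2Cl2, rt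
Reagents that add atoms: Eschenmoser's salt (N,N-dimethylmethyleneiminium iodide), C=[N+](C)C.[I-]
Why: Mannich reaction of the ester enolate with Eschenmoser's salt at −78 °C (where β-elimination of the silyloxy group is slow), quaternization and Hofmann-type elimination give the α-methylene ester; the α-carbon ends sp2 and the C3′ stereocenter is not involved.

Step 9
Reactants: 16 methyl (3R)-3-[(tert-butyldimethylsilyl)oxy]-2-methylidenebutanoate
Product: 17 (3R)-3-[(tert-butyldimethylsilyl)oxy]-2-methylidenebutanoic acid
Conditions: LiOH·H2O, THF/H2O (3:1), 0 °C → rt; then 1 M HCl to pH 3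
Reagents that add atoms: lithium hydroxide, [Li+].[OH-]
Why: Saponification of the methyl ester leaves the silyl ether and the stereocenter untouched and gives the free acid for coupling.

Step 10
Reactants: 11 (4S,5S)-4-[(1R,2Z)-1-hydroxy-3-methylpent-2-en-4-yn-1-yl]-3-methylidene-5-{[(4R)-2,2,4-trimethyl-1,3-dioxolan-4-yl]methyl}oxolan-2-one; 17 (3R)-3-[(tert-butyldimethylsilyl)oxy]-2-methylidenebutanoic acid
Product: 18 (1R,2Z)-3-methyl-1-[(2S,3R)-4-methylidene-5-oxo-2-{[(4R)-2,2,4-trimethyl-1,3-dioxolan-4-yl]methyl}oxolan-3-yl]pent-2-en-4-yn-1-yl (3R)-3-[(tert-butyldimethylsilyl)oxy]-2-methylidenebutanoate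
Conditions: DCC, DMAP (cat.), CH2Cl2, 0 °C → rt
Reagents that add atoms: none
Why: Steglich esterification acylates the hindered allylic C6 hydroxyl with retention at C6 and C3′, and also caps the (Z)-enynol so that it cannot cyclize to a furan in the later metal-mediated steps.

Step 11
Reactants: 18 acetonide ester
Product: 19 diol ester with a (2R)-2,3-dihydroxy-2-methylpropyl group on C8
Conditions: AcOH/H2O (4:1), 40 °C
Reagents that add atoms: none
Why: Mild aqueous acid should hydrolyse the acetonide faster than it cleaves the hindered secondary TBS ether or ionizes the allylic ester, releasing the primary/tertiary diol.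

Step 12
Reactants: 19 diol ester
Product: 20 α-hydroxy aldehyde with a (2R)-2-hydroxy-2-methyl-3-oxopropyl group on C8
Conditions: IBX, EtOAc, 75 °C
Reagents that add atoms: none
Why: IBX oxidizes the primary alcohol of a 1,2-diol to the α-hydroxy aldehyde without glycol cleavage and leaves the tertiary hydroxyl, the alkyne and the Michael acceptors alone.

Step 13
Reactants: 20 α-hydroxy aldehyde
Product: 21 α-hydroxy acid with a (2R)-2-carboxy-2-hydroxypropyl group on C8
Conditions: NaClO2, NaH2PO4, 2-methyl-2-butene, t-BuOH/H2O, 0 °C → rt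
Reagents that add atoms: sodium chlorite, [Na+].[O-]Cl=O
Why: Pinnick oxidation converts the aldehyde into the acid under buffered conditions, the hypochlorite by-product being scavenged by 2-methyl-2-butene so that the alkyne and the alkenes are spared.

Step 14
Reactants: 21 α-hydroxy acid
Product: 22 S-ethyl thioester of 21
Conditions: EtSH (1.1 equiv), DCC, HOBt (cat.), CH2Cl2, −10 → 0 °C
Reagents that add atoms: ethanethiol, CCS
Why: Carbodiimide activation and capture by ethanethiol give the S-ethyl thioester (the activating group for the key step), the base-free, cold conditions and near-stoichiometric thiol serving to suppress thia-Michael addition to the methylene lactone and the acrylate.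

Step 15
Reactants: 22 S-ethyl thioester
Product: 24 3′-O-TBS ether of the target, via ten-membered hydroxy ynone 23 (not isolated)
Conditions: PdCl2(dppf) (10 mol %), P(2-furyl)3 (25 mol %), CuI (1.7 equiv), i-Pr2NEt (3 equiv), degassed DMF, 50 °C, syringe-pump addition of 22 (final 2 mM)
Reagents that add atoms: none
Why: Proposed new method: zerovalent palladium, assisted by thiophilic CuI, should insert into the acyl–sulfur bond of the α-hydroxy thioester, the copper acetylide of the (Z)-enyne transmetalates, and reductive elimination forges C1–C2 to give the ten-membered α′-hydroxy ynone 23, whose tertiary hydroxyl then adds to C3 of the ynone (5-endo-dig oxa-Michael, promoted by monovalent copper and the amine) to give the furanone. The closest known reactions are the intermolecular acyl Sonogashira-type Pd/Cu coupling of thioesters with terminal alkynes to ynones and the base- or coinage-metal-mediated cyclization of acyclic α′-hydroxy ynones to 3(2H)-furanones; new is the ring-closing use of the first to make a strained cyclic enynone and its telescoping with the second. The carbocycle closes by C(sp2)–C(sp) reductive elimination from an eleven-membered palladacycle in which the Z-C4=C5 alkene and the trans-fused lactone hold the two chain ends on the same side, and the furanone closes transannularly in the 5-endo-dig mode, which also releases the bending strain of the ring alkyne. No stereocenter is formed: C10 comes unchanged from citramalic acid, and the geometry of the new C2=C3 enol ether (O and C1 cis) is dictated by the five-membered ring. The step needs ring closure over oligomerization and alkyne homocoupling, which slow addition at high dilution under exclusion of oxygen should secure, and C–S activation in preference to the lactone, the esters and the allylic C6 ester, which the much higher reactivity of the copper-activated thioester should secure. O-attack at C3 and not at C2 follows from the polarization of the ynone and from the 1,2-relationship of hydroxyl and acyl group, which allows only the five-membered closure.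

Step 16
Reactants: 24 3′-O-TBS ether of the target
Product: 25 target CNP0266753.1
Conditions: HF·pyridine, THF/pyridine, 0 °C → rt
Reagents that add atoms: none
Why: Fluoride-mediated cleavage of the secondary TBS ether under buffered HF·pyridine conditions, which the furanone, the α-methylene lactone and the acrylate ester should tolerate, releases the side-chain hydroxyl and gives the target.

**Compound list**

1 | (R)-citramalic acid [(2R)-2-hydroxy-2-methylbutanedioic acid] | OC(=O)[C@](C)(O)CC(=O)O | starting material
2 | (2R)-2-methylbutane-1,2,4-triol | OC[C@](C)(O)CCO | intermediate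
3 | 2-[(4R)-2,2,4-trimethyl-1,3-dioxolan-4-yl]ethan-1-ol | OCC[C@]1(C)COC(C)(C)O1 | intermediate
4 | methyl 2-{[(tert-butoxycarbonyl)oxy]methyl}prop-2-enoate | C=C(COC(=O)OC(C)(C)C)C(=O)OC | starting material
5 | methyl (4R)-4-hydroxy-2-methylidene-5-[(4R)-2,2,4-trimethyl-1,3-dioxolan-4-yl]pentanoate | C=C(C[C@@H](O)C[C@]1(C)COC(C)(C)O1)C(=O)OC | intermediate
6 | (5R)-3-methylidene-5-{[(4R)-2,2,4-trimethyl-1,3-dioxolan-4-yl]methyl}oxolan-2-one | C=C1C[C@H](C[C@]2(C)COC(C)(C)O2)OC1=O | intermediate
7 | (5S)-3-bromo-3-(bromomethyl)-5-{[(4R)-2,2,4-trimethyl-1,3-dioxolan-4-yl]methyl}oxolan-2-one (both C3 epimers) | BrCC1(Br)C[C@H](C[C@]2(C)COC(C)(C)O2)OC1=O | intermediate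
8 | (5S)-3-(bromomethyl)-5-{[(4R)-2,2,4-trimethyl-1,3-dioxolan-4-yl]methyl}furan-2(5H)-one | BrCC1=C[C@H](C[C@]2(C)COC(C)(C)O2)OC1=O | intermediate
9 | (2Z)-3-methylpent-2-en-4-yn-1-ol | OC/C=C(C)\C#C | starting material
10 | (2Z)-3-methylpent-2-en-4-ynal | O=C/C=C(C)\C#C | intermediate
11 | (4S,5S)-4-[(1R,2Z)-1-hydroxy-3-methylpent-2-en-4-yn-1-yl]-3-methylidene-5-{[(4R)-2,2,4-trimethyl-1,3-dioxolan-4-yl]methyl}oxolan-2-one | C=C1C(=O)O[C@@H](C[C@]2(C)COC(C)(C)O2)[C@@H]1[C@H](O)/C=C(C)\C#C | intermediate
12 | methyl (3R)-3-hydroxybutanoate | COC(=O)C[C@@H](C)O | starting material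
13 | methyl (3R)-3-[(tert-butyldimethylsilyl)oxy]butanoate | COC(=O)C[C@@H](C)O[Si](C)(C)C(C)(C)C | intermediate
14 | methyl (3R)-3-[(tert-butyldimethylsilyl)oxy]-2-[(dimethylamino)methyl]butanoate (both C2 epimers) | COC(=O)C(CN(C)C)[C@@H](C)O[Si](C)(C)C(C)(C)C | intermediate
15 | [(3R)-3-[(tert-butyldimethylsilyl)oxy]-2-(methoxycarbonyl)butyl]trimethylammonium iodide | COC(=O)C(C[N+](C)(C)C)[C@@H](C)O[Si](C)(C)C(C)(C)C.[I-] | intermediate
16 | methyl (3R)-3-[(tert-butyldimethylsilyl)oxy]-2-methylidenebutanoate | COC(=O)C(=C)[C@@H](C)O[Si](C)(C)C(C)(C)C | intermediate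
17 | (3R)-3-[(tert-butyldimethylsilyl)oxy]-2-methylidenebutanoic acid | OC(=O)C(=C)[C@@H](C)O[Si](C)(C)C(C)(C)C | intermediate
18 | (1R,2Z)-3-methyl-1-[(2S,3R)-4-methylidene-5-oxo-2-{[(4R)-2,2,4-trimethyl-1,3-dioxolan-4-yl]methyl}oxolan-3-yl]pent-2-en-4-yn-1-yl (3R)-3-[(tert-butyldimethylsilyl)oxy]-2-methylidenebutanoate | C=C1C(=O)O[C@@H](C[C@]2(C)COC(C)(C)O2)[C@@H]1[C@H](OC(=O)C(=C)[C@@H](C)O[Si](C)(C)C(C)(C)C)/C=C(C)\C#C | intermediate
19 | diol ester: 18 with the acetonide removed, C8 carrying (2R)-2,3-dihydroxy-2-methylpropyl | C=C1C(=O)O[C@@H](C[C@@](C)(O)CO)[C@@H]1[C@H](OC(=O)C(=C)[C@@H](C)O[Si](C)(C)C(C)(C)C)/C=C(C)\C#C | intermediate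
20 | α-hydroxy aldehyde: as 19, C8 carrying (2R)-2-hydroxy-2-methyl-3-oxopropyl | C=C1C(=O)O[C@@H](C[C@@](C)(O)C=O)[C@@H]1[C@H](OC(=O)C(=C)[C@@H](C)O[Si](C)(C)C(C)(C)C)/C=C(C)\C#C | intermediate
21 | α-hydroxy acid: as 19, C8 carrying (2R)-2-carboxy-2-hydroxypropyl | C=C1C(=O)O[C@@H](C[C@@](C)(O)C(=O)O)[C@@H]1[C@H](OC(=O)C(=C)[C@@H](C)O[Si](C)(C)C(C)(C)C)/C=C(C)\C#C | intermediate
22 | S-ethyl thioester of 21 (seco precursor of the key step) | C=C1C(=O)O[C@@H](C[C@@](C)(O)C(=O)SCC)[C@@H]1[C@H](OC(=O)C(=C)[C@@H](C)O[Si](C)(C)C(C)(C)C)/C=C(C)\C#C | intermediate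
23 | ten-membered α′-hydroxy ynone: (6R,7R,8S,10R)-10-hydroxy-1-oxogermacra-4Z,11(13)-dien-2-yn-8,12-olide 6-[(3R)-3-(TBS-oxy)-2-methylidenebutanoate] | C=C1C(=O)O[C@H]2C[C@@](C)(O)C(=O)C#C/C(C)=C\[C@@H](OC(=O)C(=C)[C@@H](C)O[Si](C)(C)C(C)(C)C)[C@H]12 | intermediate
24 | 3′-O-TBS ether of the target | C=C1C(=O)O[C@H]2C[C@@]3(C)OC(=CC3=O)/C(C)=C\[C@@H](OC(=O)C(=C)[C@@H](C)O[Si](C)(C)C(C)(C)C)[C@H]12 | intermediate
25 | CNP0266753.1: (6R,7R,8S,10R)-3,10-epoxy-1-oxogermacra-2,4Z,11(13)-trien-8,12-olide 6-[(3R)-3-hydroxy-2-methylidenebutanoate] | C=C1C(=O)O[C@H]2C[C@@]3(C)OC(=CC3=O)/C(C)=C\[C@@H](OC(=O)C(=C)[C@@H](C)O)[C@H]12 | target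

**Count and risks**

Total steps: 16. Longest linear sequence: 12 steps (steps 1, 2, 3, 4, 6, 10, 11, 12, 13, 14, 15, 16).

Steps most likely to fail:

1. Step 15 (Proposed new method). What may go wrong: oligomerization or alkyne homocoupling outrunning ring closure; reluctant reductive elimination to the strained ring; ionization of the allylic C6 ester by zerovalent palladium; conjugate addition of thiolate to the Michael acceptors. The fallback uses known chemistry, sets out from aldehyde 20 and comes back at 24. The terminal alkyne of 20 is iodinated (NIS, AgNO3 cat., acetone) to iodoalkyne aldehyde F1. A Nozaki–Hiyama–Kishi ring closure (CrCl2, NiCl2 cat., THF/DMF, high dilution), a reaction type known to close ten-membered enyne rings, gives the ten-membered propargylic alcohol F2 as both C1 epimers, which converge. IBX oxidation gives hydroxy ynone 23, here isolated, and Ph3PAuNTf2 (monovalent gold, CH2Cl2, rt) effects the transannular 5-endo-dig cycloisomerization to 24.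

2. Step 6. What may go wrong: erosion of the 6,7-anti selectivity through a boat-like or open transition state; Z-to-E isomerization of the enal before addition; attack through the α-carbon of the allyl unit. The fallback sets out from 8 and 10 and comes back at 18. The two are coupled under indium-mediated aqueous Barbier conditions (In, THF/H2O), and if the C6 epimer (4S,5S)-4-[(1S,2Z)-1-hydroxy-3-methylpent-2-en-4-yn-1-yl] lactone F3 is what is obtained, C6 is corrected during the esterification by a Mitsunobu reaction with acid 17 (PPh3, DIAD, inversion), giving 18.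

3. Step 3. What may go wrong: insufficient catalyst control of the aldehyde face (mismatch with the C10 center); incomplete lactonization; transfer-hydrogenative reduction of the methylene lactone. The fallback sets out from 3 and comes back at 6. IBX oxidation of 3 gives 2-[(4R)-2,2,4-trimethyl-1,3-dioxolan-4-yl]acetaldehyde F4. Allylboration with methyl 2-[(pinacolatoboryl)methyl]acrylate under a chiral phosphoric acid catalyst gives hydroxy ester 5, and acid-induced lactonization gives 6.

Further compounds
F1 | step 15 | iodoalkyne aldehyde: 20 with the terminal alkyne iodinated | C=C1C(=O)O[C@@H](C[C@@](C)(O)C=O)[C@@H]1[C@H](OC(=O)C(=C)[C@@H](C)O[Si](C)(C)C(C)(C)C)/C=C(C)\C#CI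
F2 | step 15 | ten-membered propargylic alcohol: 23 with C1 as CH(OH), both C1 epimers | C=C1C(=O)O[C@H]2C[C@@](C)(O)C(O)C#C/C(C)=C\[C@@H](OC(=O)C(=C)[C@@H](C)O[Si](C)(C)C(C)(C)C)[C@H]12
F3 | step 6 | (4S,5S)-4-[(1S,2Z)-1-hydroxy-3-methylpent-2-en-4-yn-1-yl]-3-methylidene-5-{[(4R)-2,2,4-trimethyl-1,3-dioxolan-4-yl]methyl}oxolan-2-one (C6 epimer of 11) | C=C1C(=O)O[C@@H](C[C@]2(C)COC(C)(C)O2)[C@@H]1[C@@H](O)/C=C(C)\C#C
F4 | step 3 | 2-[(4R)-2,2,4-trimethyl-1,3-dioxolan-4-yl]acetaldehyde | O=CC[C@]1(C)COC(C)(C)O1
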